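**Plan**
- Retrosynthesis: after removal of two silyl ethers, ring A and the pyran ring are cut together at C4a–C8a and C5–C6 (silanol re-added at C8a). Further cuts are the O1–C8a ester bond, C3–C4 (propargylation of an arylacetyl imide), the C2–C3 carbon from the aldehyde homologation, and on ring B the C5′–C(quaternary) bond and both O–prenyl bonds.
- Enabling feature: ring A is a resorcinol (O1 on C8a, OH on C7) sharing the C4a–C8a edge with the pyran ring. C8a–C8–C7–C6 therefore maps onto an acetoacetate-derived 1-alkoxy-1,3-bis(silyloxy)diene whose alkoxy oxygen is O1, and C4a–C5 onto an alkyne held by the O1–C2–C3–C4 chain.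
- Forward: ring B is completed first on 2,4-dihydroxybenzaldehyde (O-prenylation, silylation, Claisen shift to C5′, O-prenylation). The aldehyde is homologated to the arylacetic acid, which is propargylated, reduced, acetoacetylated and bis-silylated. One thermal step then closes the pyran ring and ring A together, and fluoride frees the two phenols.
- Stereochemistry: the only stereocentre, C3 (R), comes from alkylation of the (R)-4-benzyloxazolidinone imide and is not touched afterwards.
- Ring B enters the key step complete, so only desilylation follows it, and the ortho position that a heated aryl prenyl ether would attack is already filled.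

Key step: step 12

Notation: Ar = 5-(2-methylbut-3-en-2-yl)-4-(3-methylbut-2-enyloxy)-2-(triisopropylsilyloxy)phenyl; atom labels follow isoflavan numbering.
Assumption: the ketene acetal C=C of the key-step precursor is drawn 1Z (OSiMe3 cis to the diene chain); the 1E isomer is expected to give the same cycloadduct, since both substituents on that carbon are oxygen.

**Step 1**
Reactants: 1 2,4-dihydroxybenzaldehyde; 2 prenyl bromide (1-bromo-3-methylbut-2-ene)
Product: 3 2-hydroxy-4-(3-methylbut-2-enyloxy)benzaldehyde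
Conditions: K2CO3 (1.1 equiv), acetone, rt to 50 °C
Reagents that add atoms: 2 prenyl bromide, CC(C)=CCBr
Why: Williamson ether synthesis; the 2-OH is hydrogen-bonded to the formyl group and far less nucleophilic, so only the 4-OH is alkylated.

**Step 2**
Reactants: 3; 4 chlorotriisopropylsilane
Product: 5 4-(3-methylbut-2-enyloxy)-2-(triisopropylsilyloxy)benzaldehyde
Conditions: TIPSCl, imidazole, DMF, rt to 40 °C
Reagents that add atoms: 4 chlorotriisopropylsilane, CC(C)[Si](Cl)(C(C)C)C(C)C
Why: silyl chloride–imidazole O-silylation of the phenol; the bulky TIPS ether breaks the chelate, shields C3 and tolerates the later base, hydride and heat.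

**Step 3**
Reactants: 5
Product: 7 4-hydroxy-5-(2-methylbut-3-en-2-yl)-2-(triisopropylsilyloxy)benzaldehyde, via cyclohexadienone 6 (not isolated)
Conditions: PhNEt2, 190 °C, Ar
Reagents that add atoms: none
Why: aromatic Claisen rearrangement; the [3,3] shift inverts the prenyl group to 1,1-dimethylallyl and goes to C5, the ortho position para to the silyloxy donor and not flanked by OTIPS, after which dienone 6 enolises.

**Step 4**
Reactants: 7; 2 prenyl bromide
Product: 8 5-(2-methylbut-3-en-2-yl)-4-(3-methylbut-2-enyloxy)-2-(triisopropylsilyloxy)benzaldehyde (ArCHO)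
Conditions: K2CO3, acetone, reflux
Reagents that add atoms: 2 prenyl bromide, CC(C)=CCBr
Why: Williamson ether synthesis on the only free phenol, which is acidic (para to CHO) and therefore alkylated despite the ortho tert-alkyl group.

**Step 5**
Reactants: 8; 9 (methoxymethyl)triphenylphosphonium chloride
Product: 10 Ar–CH=CH–OMe, 1-(2-methoxyethenyl)arene (E/Z mixture)
Conditions: NaHMDS, THF, 0 °C to rt
Reagents that add atoms: 9 (methoxymethyl)triphenylphosphonium chloride, COC[P+](c1ccccc1)(c1ccccc1)c1ccccc1.[Cl-]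
Why: Wittig olefination with the methoxymethylene ylide adds the carbon that becomes C2; the non-nucleophilic amide base spares the aryl silyl ether.

**Step 6**
Reactants: 10
Product: 12 Ar–CH2–CO2H, the arylacetic acid, via arylacetaldehyde 11 (not isolated)
Conditions: 1 M aq. HCl, THF, rt; then NaClO2, NaH2PO4, 2-methylbut-2-ene (excess), t-BuOH/H2O, 0 °C to rt
Reagents that add atoms: water, O; sodium chlorite, [Na+].[O-]Cl=O
Why: acid hydrolysis of the enol ether followed directly by Pinnick oxidation of the labile aldehyde, with the alkene scavenger taking up hypochlorite so that the prenyl groups and the electron-rich ring are left alone.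

**Step 7**
Reactants: 12; 13 (R)-4-benzyl-1,3-oxazolidin-2-one
Product: 15 (R)-4-benzyl-3-(2-Ar-acetyl)-1,3-oxazolidin-2-one, via mixed pivalic anhydride 14 (not isolated)
Conditions: PivCl, Et3N, THF, −20 °C; then 13, LiCl, −20 °C to rt
Reagents that add atoms: 13 (R)-4-benzyl-1,3-oxazolidin-2-one, O=C1N[C@H](Cc2ccccc2)CO1; pivaloyl chloride, CC(C)(C)C(=O)Cl (its atoms stay only in 14)
Why: N-acylation of the auxiliary through the mixed anhydride (lithium chloride–amine variant), which attacks the less hindered arylacetyl carbonyl.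

**Step 8**
Reactants: 15; 16 propargyl bromide
Product: 18 (4R)-4-benzyl-3-[(2R)-2-Ar-pent-4-ynoyl]-1,3-oxazolidin-2-one, via sodium Z-enolate 17 (not isolated)
Conditions: NaHMDS (1.1 equiv), THF, −78 °C; propargyl bromide (3 equiv), −78 to −40 °C
Reagents that add atoms: 16 propargyl bromide, C#CCBr; sodium bis(trimethylsilyl)amide, C[Si](C)(C)[N-][Si](C)(C)C.[Na+] (sodium stays only in 17)
Why: Evans asymmetric alkylation; the chelated Z-enolate is attacked on the face opposite the benzyl group of the (R)-auxiliary, which gives the (2R) centre that becomes C3 (R).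

**Step 9**
Reactants: 18
Product: 19 (2R)-2-Ar-pent-4-yn-1-ol
Conditions: LiBH4, MeOH (1 equiv), THF, 0 °C
Reagents that add atoms: none
Why: reductive cleavage of the N-acyl oxazolidinone at the exocyclic carbonyl to the primary alcohol under conditions too weakly basic to epimerise the α-aryl centre; the auxiliary is recovered.

**Step 10**
Reactants: 19; 20 2,2,6-trimethyl-4H-1,3-dioxin-4-one
Product: 21 (2R)-2-Ar-pent-4-yn-1-yl 3-oxobutanoate
Conditions: toluene, 110 °C
Reagents that add atoms: 20 2,2,6-trimethyl-4H-1,3-dioxin-4-one, CC1=CC(=O)OC(C)(C)O1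
Why: thermal retro-[4+2] of the dioxinone releases acetylketene, which acetoacetylates the primary alcohol under neutral conditions and so forms the O1–C8a bond.

**Step 11**
Reactants: 21; 22 trimethylsilyl trifluoromethanesulfonate
Product: 24 (2R)-2-Ar-pent-4-yn-1-yl (1Z)-1,3-bis(trimethylsilyloxy)buta-1,3-dien-1-yl ether, via mono-silyl enol ether 23 (not isolated)
Conditions: TMSOTf (2.4 equiv), Et3N (3.5 equiv), Et2O, 0 °C to rt; decant from the ammonium salt, concentrate under Ar, use crude
Reagents that add atoms: 22 trimethylsilyl trifluoromethanesulfonate, C[Si](C)(C)OS(=O)(=O)C(F)(F)F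
Why: silyl triflate–amine soft enolisation, the one-pot conversion of β-keto esters into 1-alkoxy-1,3-bis(trimethylsilyloxy)buta-1,3-dienes; no amide base is used, so the terminal alkyne C–H is not metalated.

**Step 12**
Reactants: 24
Product: 26 (3R)-3-Ar-7-(trimethylsilyloxy)chroman, the 7-O-TMS, 2′-O-TIPS isoflavan, via cyclohexadiene ketal 25 (not isolated)
Conditions: mesitylene (0.02 M, degassed), 2,6-di-tert-butyl-4-methylpyridine (0.2 equiv), 150–160 °C, sealed base-washed tube, Ar; evaporate, use crude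
Reagents that add atoms: none
Why: Proposed new method: the diene C8a=C8–C7=C6 of 24 should add suprafacially to the tethered C4a≡C5 triple bond in a concerted type-1 intramolecular Diels–Alder reaction through the O1–C2–C3–C4 chain, giving the 1,4-cyclohexadiene ketal 25; its doubly allylic C8a–OSiMe3 bond then ionises to an arenium ion stabilised by O1 and O7, and loss of H-6 (net 1,4-elimination of trimethylsilanol) aromatises ring A irreversibly. The closest known reaction types are the intermolecular Diels–Alder/aromatisation of 1-alkoxy-1,3-bis(silyloxy)butadienes with acceptor-substituted alkynes to resorcinol derivatives and the thermal intramolecular [4+2] cycloaddition of unactivated dienynes; new here is an unactivated alkyne tethered through the ketene acetal oxygen. Ring A is closed by the cycloaddition itself (bonds C4a–C8a and C5–C6), and the pyran ring closes in the same event, 6-exo-dig with respect to the alkyne, when C8a bonds to C4a. No stereocentre is formed in 26 (C8a of 25 is lost on aromatisation), and C3 from step 8 is a spectator. The step needs regiocontrol, which the tether length enforces; it needs retention of O1 rather than opening of the pyran ring, which the better silanolate leaving group, the endocyclic and poorly aligned C8a–O1 bond and the buffered aprotic medium favour; and it needs the aryl prenyl ether to survive, which the already occupied C5′ helps. The 1Z ketene acetal puts only the small OSiMe3 group inside the s-cis diene and the tether outside.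

**Step 13**
Reactants: 26
Product: 27 manuifolin D, (3R)-7,2′-dihydroxy-4′-(3-methylbut-2-enyloxy)-5′-(2-methylbut-3-en-2-yl)isoflavan
Conditions: TBAF (2.5 equiv), AcOH (2.5 equiv), THF, 0 °C
Reagents that add atoms: none
Why: fluoride cleavage of both aryl silyl ethers; acetic acid buffers the phenoxides, and the prenyl ether, the allyl group and C3 are inert.

**Compound list**
1 | 2,4-dihydroxybenzaldehyde | O=Cc1ccc(O)cc1O | starting material
2 | prenyl bromide (1-bromo-3-methylbut-2-ene) | CC(C)=CCBr | starting material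
3 | 2-hydroxy-4-(3-methylbut-2-enyloxy)benzaldehyde | O=Cc1ccc(OCC=C(C)C)cc1O | intermediate
4 | chlorotriisopropylsilane | CC(C)[Si](Cl)(C(C)C)C(C)C | starting material
5 | 4-(3-methylbut-2-enyloxy)-2-(triisopropylsilyloxy)benzaldehyde | O=Cc1ccc(OCC=C(C)C)cc1O[Si](C(C)C)(C(C)C)C(C)C | intermediate
6 | 3-(2-methylbut-3-en-2-yl)-4-oxo-6-(triisopropylsilyloxy)cyclohexa-1,5-diene-1-carbaldehyde (Claisen dienone, not isolated) | O=CC1=CC(C(C)(C)C=C)C(=O)C=C1O[Si](C(C)C)(C(C)C)C(C)C | intermediate
7 | 4-hydroxy-5-(2-methylbut-3-en-2-yl)-2-(triisopropylsilyloxy)benzaldehyde | O=Cc1cc(C(C)(C)C=C)c(O)cc1O[Si](C(C)C)(C(C)C)C(C)C | intermediate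
8 | 5-(2-methylbut-3-en-2-yl)-4-(3-methylbut-2-enyloxy)-2-(triisopropylsilyloxy)benzaldehyde | O=Cc1cc(C(C)(C)C=C)c(OCC=C(C)C)cc1O[Si](C(C)C)(C(C)C)C(C)C | intermediate
9 | (methoxymethyl)triphenylphosphonium chloride | COC[P+](c1ccccc1)(c1ccccc1)c1ccccc1.[Cl-] | starting material
10 | Ar–CH=CH–OMe, 1-(2-methoxyethenyl)arene (E/Z mixture) | COC=Cc1cc(C(C)(C)C=C)c(OCC=C(C)C)cc1O[Si](C(C)C)(C(C)C)C(C)C | intermediate
11 | Ar–CH2–CHO, arylacetaldehyde (not isolated) | O=CCc1cc(C(C)(C)C=C)c(OCC=C(C)C)cc1O[Si](C(C)C)(C(C)C)C(C)C | intermediate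
12 | Ar–CH2–CO2H, arylacetic acid | OC(=O)Cc1cc(C(C)(C)C=C)c(OCC=C(C)C)cc1O[Si](C(C)C)(C(C)C)C(C)C | intermediate
13 | (R)-4-benzyl-1,3-oxazolidin-2-one | O=C1N[C@H](Cc2ccccc2)CO1 | starting material
14 | arylacetic pivalic mixed anhydride (not isolated) | CC(C)(C)C(=O)OC(=O)Cc1cc(C(C)(C)C=C)c(OCC=C(C)C)cc1O[Si](C(C)C)(C(C)C)C(C)C | intermediate
15 | (R)-4-benzyl-3-(2-Ar-acetyl)-1,3-oxazolidin-2-one | O=C(Cc1cc(C(C)(C)C=C)c(OCC=C(C)C)cc1O[Si](C(C)C)(C(C)C)C(C)C)N1[C@H](Cc2ccccc2)COC1=O | intermediate
16 | propargyl bromide | C#CCBr | starting material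
17 | sodium (Z)-enolate of 15 (not isolated) | [Na+].[O-]/C(=C\c1cc(C(C)(C)C=C)c(OCC=C(C)C)cc1O[Si](C(C)C)(C(C)C)C(C)C)N1[C@H](Cc2ccccc2)COC1=O | intermediate
18 | (4R)-4-benzyl-3-[(2R)-2-Ar-pent-4-ynoyl]-1,3-oxazolidin-2-one | O=C([C@H](CC#C)c1cc(C(C)(C)C=C)c(OCC=C(C)C)cc1O[Si](C(C)C)(C(C)C)C(C)C)N1[C@H](Cc2ccccc2)COC1=O | intermediate
19 | (2R)-2-Ar-pent-4-yn-1-ol | OC[C@H](CC#C)c1cc(C(C)(C)C=C)c(OCC=C(C)C)cc1O[Si](C(C)C)(C(C)C)C(C)C | intermediate
20 | 2,2,6-trimethyl-4H-1,3-dioxin-4-one | CC1=CC(=O)OC(C)(C)O1 | starting material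
21 | (2R)-2-Ar-pent-4-yn-1-yl 3-oxobutanoate | CC(=O)CC(=O)OC[C@H](CC#C)c1cc(C(C)(C)C=C)c(OCC=C(C)C)cc1O[Si](C(C)C)(C(C)C)C(C)C | intermediate
22 | trimethylsilyl trifluoromethanesulfonate | C[Si](C)(C)OS(=O)(=O)C(F)(F)F | starting material
23 | (2R)-2-Ar-pent-4-yn-1-yl 3-(trimethylsilyloxy)but-2-enoate (E/Z, not isolated) | CC(O[Si](C)(C)C)=CC(=O)OC[C@H](CC#C)c1cc(C(C)(C)C=C)c(OCC=C(C)C)cc1O[Si](C(C)C)(C(C)C)C(C)C | intermediate
24 | (2R)-2-Ar-pent-4-yn-1-yl (1Z)-1,3-bis(trimethylsilyloxy)buta-1,3-dien-1-yl ether (key-step precursor) | C=C(O[Si](C)(C)C)/C=C(\O[Si](C)(C)C)OC[C@H](CC#C)c1cc(C(C)(C)C=C)c(OCC=C(C)C)cc1O[Si](C(C)C)(C(C)C)C(C)C | intermediate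
25 | (3R)-3-Ar-7,8a-bis(trimethylsilyloxy)-3,4,6,8a-tetrahydro-2H-chromene (cycloadduct, not isolated) | C[Si](C)(C)OC1=CC2(O[Si](C)(C)C)OC[C@@H](c3cc(C(C)(C)C=C)c(OCC=C(C)C)cc3O[Si](C(C)C)(C(C)C)C(C)C)CC2=CC1 | intermediate
26 | (3R)-3-Ar-7-(trimethylsilyloxy)chroman (key-step product) | C[Si](C)(C)Oc1ccc2c(c1)OC[C@@H](c3cc(C(C)(C)C=C)c(OCC=C(C)C)cc3O[Si](C(C)C)(C(C)C)C(C)C)C2 | intermediate
27 | manuifolin D | C=CC(C)(C)c1cc([C@@H]2COc3cc(O)ccc3C2)c(O)cc1OCC=C(C)C | target

**Count**
Total steps: 13. Longest linear sequence: 13 steps (1 to 27); the route is fully linear.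

**Steps most likely to fail**

Step 12 (Proposed new method). The cycloaddition onto the unactivated alkyne may be slower than silatropic rearrangement or protodesilylation of the ketene acetal, so that the diene is consumed unproductively or returned as 21. The cycloadduct may also aromatise by expelling the ring oxygen instead of silanol, which opens the pyran ring. The fallback uses known chemistry and buys ring A instead of building it. It sets out from imide 15. Commercial 3-bromo-4-methylphenol F1 is silylated with 4 (imidazole, DMF) to (3-bromo-4-methylphenoxy)triisopropylsilane F2, and radical benzylic bromination (NBS, AIBN, PhCF3, 80 °C) gives [3-bromo-4-(bromomethyl)phenoxy]triisopropylsilane F3. Enolate 17, made from 15 as in step 8, is alkylated with F3 on the same face to (4R)-4-benzyl-3-[(2R)-2-Ar-3-(2-bromo-4-triisopropylsilyloxyphenyl)propanoyl]-1,3-oxazolidin-2-one F4. LiBH4 reduction as in step 9 gives (2R)-2-Ar-3-(2-bromo-4-triisopropylsilyloxyphenyl)propan-1-ol F5. Copper-catalysed intramolecular O-arylation (CuI, 3,4,7,8-tetramethyl-1,10-phenanthroline, K3PO4, toluene, 110 °C) closes the pyran ring to (3R)-3-Ar-7-(triisopropylsilyloxy)chroman F6. The conditions of step 13 convert F6 into 27, where the fallback rejoins the route.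

Step 11. Silylation at the ester oxygen may stay incomplete, or the ketene acetal may hydrolyse during concentration, so that mixtures of 21, 23 and 24 enter the thermolysis; 24 cannot be purified. The fallback leaves the trimethylsilyl series for one in which diene and cycloaddition product can be handled and purified. It sets out from 21. tert-Butyldimethylsilyl triflate and Et3N (CH2Cl2, 0 °C to rt) would give, by way of (2R)-2-Ar-pent-4-yn-1-yl 3-(tert-butyldimethylsilyloxy)but-2-enoate F7, the (2R)-2-Ar-pent-4-yn-1-yl (1Z)-1,3-bis(tert-butyldimethylsilyloxy)buta-1,3-dien-1-yl ether F8, which can be filtered through base-deactivated alumina. Thermolysis as in step 12 would pass through (3R)-3-Ar-7,8a-bis(tert-butyldimethylsilyloxy)-3,4,6,8a-tetrahydro-2H-chromene F9 and give the chromatographable (3R)-3-Ar-7-(tert-butyldimethylsilyloxy)chroman F10. The conditions of step 13 then lead to 27, where the fallback rejoins the route.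

Step 3. At 190 °C the prenyl group may be lost from oxygen (deprenylation), and the ortho-(1,1-dimethylallyl)phenol may rearrange further or cyclise onto its hydroxyl group; migration to C3 is the smaller worry. The fallback makes the quaternary benzylic carbon by cross-coupling instead of a sigmatropic shift. It sets out from 1. Bromination (Br2, AcOH) gives 5-bromo-2,4-dihydroxybenzaldehyde F11. The unchelated 4-OH is silylated (TBSCl, imidazole, CH2Cl2, 0 °C) to 5-bromo-4-(tert-butyldimethylsilyloxy)-2-hydroxybenzaldehyde F12, and the 2-OH with TIPSOTf/2,6-lutidine to 5-bromo-4-(tert-butyldimethylsilyloxy)-2-(triisopropylsilyloxy)benzaldehyde F13. A γ-selective Suzuki–Miyaura coupling with purchased 3-methylbut-2-enylboronic acid pinacol ester F14 (Pd catalyst with a bulky biaryl phosphine, K3PO4, THF/H2O) gives 4-(tert-butyldimethylsilyloxy)-5-(2-methylbut-3-en-2-yl)-2-(triisopropylsilyloxy)benzaldehyde F15. K2CO3 in MeOH at 0 °C removes the labile silyl ether para to the formyl group and returns 7, where the fallback rejoins the route.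

**Further compounds**
F1 | step 12 | 3-bromo-4-methylphenol (purchased) | Cc1ccc(O)cc1Br
F2 | step 12 | (3-bromo-4-methylphenoxy)triisopropylsilane | Cc1ccc(O[Si](C(C)C)(C(C)C)C(C)C)cc1Br
F3 | step 12 | [3-bromo-4-(bromomethyl)phenoxy]triisopropylsilane | BrCc1ccc(O[Si](C(C)C)(C(C)C)C(C)C)cc1Br
F4 | step 12 | (4R)-4-benzyl-3-[(2R)-2-Ar-3-(2-bromo-4-triisopropylsilyloxyphenyl)propanoyl]-1,3-oxazolidin-2-one | O=C([C@H](Cc1ccc(O[Si](C(C)C)(C(C)C)C(C)C)cc1Br)c1cc(C(C)(C)C=C)c(OCC=C(C)C)cc1O[Si](C(C)C)(C(C)C)C(C)C)N1[C@H](Cc2ccccc2)COC1=O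
F5 | step 12 | (2R)-2-Ar-3-(2-bromo-4-triisopropylsilyloxyphenyl)propan-1-ol | OC[C@H](Cc1ccc(O[Si](C(C)C)(C(C)C)C(C)C)cc1Br)c1cc(C(C)(C)C=C)c(OCC=C(C)C)cc1O[Si](C(C)C)(C(C)C)C(C)C
F6 | step 12 | (3R)-3-Ar-7-(triisopropylsilyloxy)chroman | CC(C)[Si](Oc1ccc2c(c1)OC[C@@H](c3cc(C(C)(C)C=C)c(OCC=C(C)C)cc3O[Si](C(C)C)(C(C)C)C(C)C)C2)(C(C)C)C(C)C
F7 | step 11 | (2R)-2-Ar-pent-4-yn-1-yl 3-(tert-butyldimethylsilyloxy)but-2-enoate | CC(O[Si](C)(C)C(C)(C)C)=CC(=O)OC[C@H](CC#C)c1cc(C(C)(C)C=C)c(OCC=C(C)C)cc1O[Si](C(C)C)(C(C)C)C(C)C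
F8 | step 11 | (2R)-2-Ar-pent-4-yn-1-yl (1Z)-1,3-bis(tert-butyldimethylsilyloxy)buta-1,3-dien-1-yl ether | C=C(O[Si](C)(C)C(C)(C)C)/C=C(\O[Si](C)(C)C(C)(C)C)OC[C@H](CC#C)c1cc(C(C)(C)C=C)c(OCC=C(C)C)cc1O[Si](C(C)C)(C(C)C)C(C)C
F9 | step 11 | (3R)-3-Ar-7,8a-bis(tert-butyldimethylsilyloxy)-3,4,6,8a-tetrahydro-2H-chromene | CC(C)(C)[Si](C)(C)OC1=CC2(O[Si](C)(C)C(C)(C)C)OC[C@@H](c3cc(C(C)(C)C=C)c(OCC=C(C)C)cc3O[Si](C(C)C)(C(C)C)C(C)C)CC2=CC1
F10 | step 11 | (3R)-3-Ar-7-(tert-butyldimethylsilyloxy)chroman | CC(C)(C)[Si](C)(C)Oc1ccc2c(c1)OC[C@@H](c3cc(C(C)(C)C=C)c(OCC=C(C)C)cc3O[Si](C(C)C)(C(C)C)C(C)C)C2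
F11 | step 3 | 5-bromo-2,4-dihydroxybenzaldehyde | O=Cc1cc(Br)c(O)cc1O
F12 | step 3 | 5-bromo-4-(tert-butyldimethylsilyloxy)-2-hydroxybenzaldehyde | O=Cc1cc(Br)c(O[Si](C)(C)C(C)(C)C)cc1O
F13 | step 3 | 5-bromo-4-(tert-butyldimethylsilyloxy)-2-(triisopropylsilyloxy)benzaldehyde | O=Cc1cc(Br)c(O[Si](C)(C)C(C)(C)C)cc1O[Si](C(C)C)(C(C)C)C(C)C
F14 | step 3 | 3-methylbut-2-enylboronic acid pinacol ester (purchased) | CC(C)=CCB1OC(C)(C)C(C)(C)O1
F15 | step 3 | 4-(tert-butyldimethylsilyloxy)-5-(2-methylbut-3-en-2-yl)-2-(triisopropylsilyloxy)benzaldehyde | O=Cc1cc(C(C)(C)C=C)c(O[Si](C)(C)C(C)(C)C)cc1O[Si](C(C)C)(C(C)C)C(C)C
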